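The rate constants were set for the occasion; what happens was integrated by code.

A one-step world carries starting material straight to target, so that yield equals conversion, but the flasks asked about here feed a shared pool, and the hunch of a third of whatever converts needs testing against that pool.

common to all: starting material 0.28 M; gas 120 mM (held); time 3.0 min

| run | temperature |
|---|---|
| Wednesday's | −20 °C |
| Monday's | 20 °C |
| Sunday's | 0 °C |
| Saturday's | 40 °C |

    starting material + coupling partner → intermediate + released group (k1 = 0.053 L mol⁻¹ s⁻¹, Ea1 = 49.0 kJ mol⁻¹)
    intermediate ⇌ target (K2 = 1.9, k2 = 0.074 s⁻¹, Ea2 = 78.0 kJ mol⁻¹, ΔH2 = −4.00 kJ mol⁻¹)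
    intermediate ⇌ isomer of the product (K3 = 2.5, k3 = 0.030 s⁻¹, Ea3 = 83.0 kJ mol⁻¹, ΔH3 = −69.0 kJ mol⁻¹)
    gas ⇌ coupling partner, rate k4*(csat - [coupling partner]) (k4 = 0.051 s⁻¹, csat = 120 mM)
    (constants at 20 °C)

- at the start none of coupling partner is dissolved
- the list of constants is for 20 °C, to be carried to other temperatures by the activation energies and enthalpies

- the flask that comes out highest in amount of target, in percent of the starting material charged, or "all alike" when all lie within 1.5 percentage points (Wednesday's / Monday's / Sunday's / Saturday's / all alike)
- target at the end, in percent of the starting material charged, Wednesday's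
- target at the end, in percent of the starting material charged, Monday's
- target at the end, in percent of the starting material charged, Sunday's
- target at the end, in percent of the starting material charged, Saturday's

1. Intermediate, target and isomer of the product form the pool; with K_T for intermediate ⇌ target and K_Q for intermediate ⇌ isomer, target's fraction of a balanced pool at 20 °C is K_T/(1 + K_T + K_Q) = 35.2 %, and this fraction is the equilibrium share φ, whose statistical zero, with both constants at 1, is the hunch's a third.

2. Warming moves K_T little, to 1.71 at 40 °C, but carries K_Q from 219 at −20 °C down to 0.410, so φ runs 1.11 % on Wednesday's, 9.31 % on Sunday's and 54.8 % on Saturday's, the highest of the flasks.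

3. On Saturday's the pool should balance as it fills (thermodynamic control), because the isomer step's forward time of 3.79 s is far shorter than the feed time of 43.5 s with partner at saturation.

4. Integrating the rates, with S for starting material and C for coupling partner, gives ln(S₀/S) = k₁·csat·t − (k₁/k₄)(C + S₀ − S); for Saturday's, putting C at csat and S₀ − S at S₀ gives 2.63, an estimated conversion of 92.8 %, and φ times that gives an estimated target of 50.9 %.

5. Monday's, with partner taken at csat throughout, is estimated to convert 68.2 %, and φ times that gives roughly 24.0 %, less than the estimate for Saturday's. The φ reckoning stops at the cold flasks, whose isomer-step times of 6.72 min on Sunday's and 121 min on Wednesday's exceed the run. Their conversions with partner taken at csat, 23.1 % on Sunday's and 4.66 % on Wednesday's, lie below the estimated target of Saturday's, so the pick is Saturday's.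

The forecast named Saturday's, with 0.15 %, 6.4 %, 22.6 % and 51.2 % from coldest to hottest, saying of the hottest flask that “the equilibrium fraction (0.55) is reached quickly”.

The simulation gives Saturday's as highest, with 0.153 %, 6.45 %, 22.7 % and 51.2 % in the same order.

On Saturday's, the half-life of intermediate by the forward isomer step alone, 2.6 s at 3.00 min, stands against 1.01 min for half of the first step's turnover up to that time, and target holds 54.7 % of the pool at 3.00 min, beside a φ of 54.8 %. On Monday's, the pool at 3.00 min is still unbalanced at 39.2 % target, but with starting material at 0 % after 30.0 min, target reads 35.2 %, beside a φ of 35.2 %.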